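**Retrosynthetic overview**
1. Target 22 ⇐ 21 ⇐ 20 by desilylation and carbonate methanolysis. The interflavan bond C4(upper)–C6(lower) is made last, by boron-templated syn transfer of the lower aryl group onto C4 of the upper 3,4-cis-diol (cyclic boronate 19). Both units therefore come from one monomer, diol 14: the upper unit as such, the lower unit as carbonate/6-boronic acid 18.
2. Monomer 14 ⇐ gem-diacetate 11 of a trans-2-aryl-2,3-dihydrobenzofuran-3-carbaldehyde. The five-membered O-heterocycle (O1, C2, C3, C3a, C7a) is enlarged to the six-membered ring C by a 1,2-shift of the ring-A carbon from C3 to the exocyclic carbon (the future C4), while the neighbouring acetoxy group delivers O3.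
3. Enabling feature: in the lower unit, C4a of ring A is para to the C7 oxygen and ortho to O1, so this carbon bridges and migrates easily (phenonium ion); and the cis-3,4-diol of ring C is what a cis-fused 1,3-dioxolan-2-ylium ion on C3/C4 releases on hydrolysis.
4. 11 ⇐ trans ester 9 ⇐ diazo ester 7 (enantioselective dirhodium-catalysed benzylic C–H insertion closes the dihydrofuran ring and sets C2) ⇐ arylacetate 5 + benzyl alcohol 3.
5. Ring order: rings A and B are bought; dihydrofuran ring (step 6); ring C by ring expansion (step 9, serving both flavan units); no ring is closed afterwards (boronate and carbonate rings are temporary).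

Key step: step 9

Assumption: Rh2(R-PTTL)4 is taken to give the (2S)-dihydrobenzofuran needed for the (2R)-flavan; if its sense of induction is the opposite, the mirror-image catalyst Rh2(S-PTTL)4 is used and nothing else changes. (TIPS = triisopropylsilyl.)

**Step 1**
Reactants: 1 3,4-dihydroxybenzaldehyde
Product: 2 3,4-bis(triisopropylsilyloxy)benzaldehyde
Conditions: TIPSCl (2.4 equiv), imidazole, DMF, rt
Reagents that add atoms: chlorotriisopropylsilane, CC(C)[Si](Cl)(C(C)C)C(C)C
Why: Standard imidazole-mediated silylation of both phenolic hydroxyls; no stereocentre is involved.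

**Step 2**
Reactants: 2 3,4-bis(triisopropylsilyloxy)benzaldehyde
Product: 3 [3,4-bis(triisopropylsilyloxy)phenyl]methanol
Conditions: NaBH4, THF/EtOH, 0 °C
Reagents that add atoms: none
Why: Borohydride reduction of an aryl aldehyde; the aryl silyl ethers should survive brief contact at 0 °C.

**Step 3**
Reactants: 4 methyl 2-(2,4-dihydroxyphenyl)acetate
Product: 5 methyl 2-[2-hydroxy-4-(triisopropylsilyloxy)phenyl]acetate
Conditions: TIPSCl (1.05 equiv), imidazole, CH2Cl2, 0 °C
Reagents that add atoms: chlorotriisopropylsilane, CC(C)[Si](Cl)(C(C)C)C(C)C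
Why: The bulky silyl chloride should discriminate the unhindered 4-OH from the 2-OH flanked by the CH2CO2Me arm (sterically controlled monosilylation).

**Step 4**
Reactants: 5 methyl 2-[2-hydroxy-4-(triisopropylsilyloxy)phenyl]acetate; 3 [3,4-bis(triisopropylsilyloxy)phenyl]methanol
Product: 6 methyl 2-[2-{[3,4-bis(triisopropylsilyloxy)phenyl]methoxy}-4-(triisopropylsilyloxy)phenyl]acetate
Conditions: PPh3, DIAD, THF, 0 °C → rt
Reagents that add atoms: none
Why: Mitsunobu etherification of a phenol with a primary benzylic alcohol under neutral conditions that leave the aryl silyl ethers untouched.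

**Step 5**
Reactants: 6 methyl 2-[2-{[3,4-bis(triisopropylsilyloxy)phenyl]methoxy}-4-(triisopropylsilyloxy)phenyl]acetate
Product: 7 methyl 2-diazo-2-[2-{[3,4-bis(triisopropylsilyloxy)phenyl]methoxy}-4-(triisopropylsilyloxy)phenyl]acetate
Conditions: p-ABSA, DBU, MeCN, 0 °C → rt
Reagents that add atoms: 4-acetamidobenzenesulfonyl azide, CC(=O)Nc1ccc(cc1)S(=O)(=O)N=[N+]=[N-]
Why: Regitz diazo transfer to an arylacetate gives the donor/acceptor diazo ester.

**Step 6**
Reactants: 7 methyl 2-diazo-2-[2-{[3,4-bis(triisopropylsilyloxy)phenyl]methoxy}-4-(triisopropylsilyloxy)phenyl]acetate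
Product: 9 methyl (2S,3S)-2-[3,4-bis(triisopropylsilyloxy)phenyl]-6-(triisopropylsilyloxy)-2,3-dihydro-1-benzofuran-3-carboxylate (trans), via cis ester 8 (not isolated)
Conditions: Rh2(R-PTTL)4 [dirhodium tetrakis(N-phthaloyl-(R)-tert-leucinate)] (1 mol %), toluene, −60 → 0 °C; then DBU (0.3 equiv), 40 °C
Reagents that add atoms: none
Why: Enantioselective intramolecular 1,5 C–H insertion of the dirhodium carbenoid into the benzylic ether C–H (a known reaction of 2-benzyloxyphenyl diazoacetates) closes the dihydrofuran ring and sets C2 under catalyst control as the cis ester, and DBU then epimerises only the acidic C3 to the more stable trans ester while C2 stays untouched.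

**Step 7**
Reactants: 9 methyl (2S,3S)-2-[3,4-bis(triisopropylsilyloxy)phenyl]-6-(triisopropylsilyloxy)-2,3-dihydro-1-benzofuran-3-carboxylate
Product: 10 (2S,3S)-2-[3,4-bis(triisopropylsilyloxy)phenyl]-6-(triisopropylsilyloxy)-2,3-dihydro-1-benzofuran-3-carbaldehyde (trans)
Conditions: i-Bu2AlH (1.1 equiv), CH2Cl2, −78 °C; Rochelle salt work-up
Reagents that add atoms: none
Why: Partial reduction of the methyl ester through the tetrahedral aluminium hemiacetal at −78 °C; the trans aldehyde is the more stable C3 epimer and is used at once.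

**Step 8**
Reactants: 10 (2S,3S)-2-[3,4-bis(triisopropylsilyloxy)phenyl]-6-(triisopropylsilyloxy)-2,3-dihydro-1-benzofuran-3-carbaldehyde
Product: 11 [(2S,3S)-2-[3,4-bis(triisopropylsilyloxy)phenyl]-6-(triisopropylsilyloxy)-2,3-dihydro-1-benzofuran-3-yl]methylene diacetate (trans gem-diacetate)
Conditions: Ac2O (3 equiv), Sc(OTf)3 (2 mol %), MeCN, 0 °C
Reagents that add atoms: acetic anhydride, CC(=O)OC(C)=O
Why: Lewis-acid-catalysed acylal formation from an aldehyde and acetic anhydride gives a gem-diacetate that carries both the leaving group and the neighbouring group for step 9.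

**Step 9**
Reactants: 11 [(2S,3S)-2-[3,4-bis(triisopropylsilyloxy)phenyl]-6-(triisopropylsilyloxy)-2,3-dihydro-1-benzofuran-3-yl]methylene diacetate
Product: 14 (2R,3S,4S)-2-[3,4-bis(triisopropylsilyloxy)phenyl]-7-(triisopropylsilyloxy)-3,4-dihydro-2H-chromene-3,4-diol (2,3-trans-3,4-cis), via dioxolanylium triflate 12 (not isolated), via hydroxy acetate 13 (not isolated)
Conditions: TMSOTf (1.3 equiv), CH2Cl2 (0.02 M), −78 → −40 °C; then aq. NaHCO3/THF, −40 → 0 °C; then K2CO3 (cat.), MeOH, 0 °C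
Reagents that add atoms: none
Why: Proposed new method: TMSOTf removes one acetoxy group of the gem-diacetate to give an acyloxycarbenium ion at the exocyclic carbon; aryl carbon C3a, activated by the para silyloxy group and the ortho ring oxygen, bridges to it (phenonium ion, spiro three-membered ring) and shifts from C3 to this carbon, which enlarges the dihydrofuran ring to the pyran ring and turns the exocyclic carbon into C4. The acetoxy group remaining on C4 opens the bridged ion at C3 from the side opposite to the departing aryl bond (5-exo-tet closure of the dioxolan-2-ylium ring, inversion at C3), so the 2,3-trans dihydrobenzofuran should give the 2,3-trans flavan while C2, set in step 6, is untouched. C4 is controlled by the cis ring fusion of the dioxolan-2-ylium ion, the resting state to which any C4 epimer returns by reionisation under the Lewis acid; bicarbonate water then attacks the dioxolanylium carbon and not C4, as in the Woodward cis-hydroxylation, and methanolysis of the hydroxy acetate leaves the cis-3,4-diol. The closest known reaction types are the acid-promoted 1,2-aryl shift of α-aryl aldehydes (aldehyde–ketone rearrangement), phenonium-mediated Wagner–Meerwein ring expansions of benzo-fused cycloalkylmethyl cations, and acetoxonium (Woodward–Prévost) cis-dihydroxylation. The step needs aryl migration to outrun loss of H3 (enol acetate formation, or hydride shift and aromatisation to the benzofuran); the doubly oxygen-activated migrating ring and non-basic conditions at low temperature should secure this, and the trans arrangement at C2/C3 keeps ring B from closing onto the cation.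

**Step 10**
Reactants: 14 (2R,3S,4S)-2-[3,4-bis(triisopropylsilyloxy)phenyl]-7-(triisopropylsilyloxy)-3,4-dihydro-2H-chromene-3,4-diol
Product: 15 (2R,3R,4S)-2-[3,4-bis(triisopropylsilyloxy)phenyl]-7-(triisopropylsilyloxy)-3,4-dihydro-2H-chromene-3,4-diyl carbonate (cis-fused cyclic carbonate)
Conditions: CDI (1.5 equiv), CH2Cl2, rt
Reagents that add atoms: 1,1'-carbonyldiimidazole, O=C(n1ccnc1)n1ccnc1
Why: A cis-1,2-diol closes readily to the five-membered cyclic carbonate, which makes the benzylic C4–O bond resistant to ionisation in the later Lewis-acid step.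

**Step 11**
Reactants: 15 (2R,3R,4S)-2-[3,4-bis(triisopropylsilyloxy)phenyl]-7-(triisopropylsilyloxy)-3,4-dihydro-2H-chromene-3,4-diyl carbonate
Product: 16 6-bromo derivative of 15 (bromine on ring A at C6; same configuration)
Conditions: NBS (1.0 equiv), MeCN, −20 °C
Reagents that add atoms: N-bromosuccinimide, O=C1CCC(=O)N1Br
Why: Electrophilic aromatic bromination should go to C6 of ring A, the only position para to the alkyl aryl ether oxygen O1 and less hindered than C8 (between O1 and the silyloxy group), while ring B, activated by silyloxy groups only, is less reactive.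

**Step 12**
Reactants: 16 6-bromo-(2R,3R,4S)-2-[3,4-bis(triisopropylsilyloxy)phenyl]-7-(triisopropylsilyloxy)-3,4-dihydro-2H-chromene-3,4-diyl carbonate
Product: 18 [(2R,3R,4S)-2-[3,4-bis(triisopropylsilyloxy)phenyl]-3,4-(carbonyldioxy)-7-(triisopropylsilyloxy)-3,4-dihydro-2H-chromen-6-yl]boronic acid, via pinacol boronate 17 (not isolated)
Conditions: B2pin2, Pd(dppf)Cl2 (3 mol %), KOAc, 1,4-dioxane, 80 °C; then NaIO4, NH4OAc, acetone/H2O, rt
Reagents that add atoms: bis(pinacolato)diboron, CC1(C)OB(OC1(C)C)B1OC(C)(C)C(C)(C)O1; water, O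
Why: Miyaura borylation of the aryl bromide followed by oxidative removal of pinacol with periodate gives the free boronic acid, and the carbonate and silyl ethers should tolerate KOAc and the neutral periodate buffer.

**Step 13**
Reactants: 14 (2R,3S,4S)-2-[3,4-bis(triisopropylsilyloxy)phenyl]-7-(triisopropylsilyloxy)-3,4-dihydro-2H-chromene-3,4-diol; 18 the 6-boronic acid of the lower-unit carbonate
Product: 20 hexakis-O-TIPS (4→6)-linked dimer with free upper 3-OH and lower 3,4-cyclic carbonate (upper unit 2,3-trans-3,4-cis with the lower C6 on C4; configuration as in the target), via cyclic boronate 19 (not isolated)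
Conditions: 4 Å MS, CH2Cl2, rt; then TMSOTf (1.1 equiv), −78 → −30 °C; aq. NaHCO3
Reagents that add atoms: none
Why: Proposed new method: the cis-3,4-diol of 14 and boronic acid 18 condense to cyclic boronate 19, TMSOTf ionises the benzylic C4–O bond (cation stabilised by the para silyloxy group and O1) while boron stays bound to O3 on the face of the former diol, and the electron-rich aryl group is transferred from boron to C4 through a five-membered cyclic transition state (ipso substitution at C6 of the lower unit), which can only give the 3,4-cis product and fixes the 4→6 regiochemistry; the closest known reaction types are the Petasis borono-Mannich reaction, hydroxyl-directed additions of boronates to cyclic N-acyliminium and oxocarbenium ions, and boron-mediated aglycon delivery.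

**Step 14**
Reactants: 20 hexakis-O-TIPS dimer with lower 3,4-cyclic carbonate
Product: 21 hexakis-O-TIPS dimer with free upper 3-OH and free lower 3,4-cis-diol
Conditions: K2CO3 (cat.), MeOH/THF, 0 °C
Reagents that add atoms: none
Why: Base-catalysed transesterification of the cyclic carbonate with methanol is much faster than attack on the aryl silyl ethers at 0 °C, and removing the carbonate before the phenols are freed avoids 1,6-elimination to a quinone methide at C4 of the lower unit.

**Step 15**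
Reactants: 21 hexakis-O-TIPS dimer triol
Product: 22 target, fisetinidol-(4β→6)-2,3-trans-3,4-cis-leucofisetinidin (CNP0280090.1)
Conditions: TBAF (8 equiv), AcOH (8 equiv), THF, 0 °C → rt, argon; Sephadex LH-20
Reagents that add atoms: none
Why: Fluoride cleaves the six aryl silyl ethers under acetic acid buffering, so that no phenoxide para to the benzylic C4–OH and no catecholate is exposed to base, and no stereocentre is touched.

**Compound list**
1 | 3,4-dihydroxybenzaldehyde | O=Cc1ccc(O)c(O)c1 | starting material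
2 | 3,4-bis(triisopropylsilyloxy)benzaldehyde | O=Cc1ccc(O[Si](C(C)C)(C(C)C)C(C)C)c(O[Si](C(C)C)(C(C)C)C(C)C)c1 | intermediate
3 | [3,4-bis(triisopropylsilyloxy)phenyl]methanol | OCc1ccc(O[Si](C(C)C)(C(C)C)C(C)C)c(O[Si](C(C)C)(C(C)C)C(C)C)c1 | intermediate
4 | methyl 2-(2,4-dihydroxyphenyl)acetate | COC(=O)Cc1ccc(O)cc1O | starting material
5 | methyl 2-[2-hydroxy-4-(triisopropylsilyloxy)phenyl]acetate | COC(=O)Cc1ccc(O[Si](C(C)C)(C(C)C)C(C)C)cc1O | intermediate
6 | methyl 2-[2-{[3,4-bis(TIPS-oxy)phenyl]methoxy}-4-(TIPS-oxy)phenyl]acetate | COC(=O)Cc1ccc(O[Si](C(C)C)(C(C)C)C(C)C)cc1OCc1ccc(O[Si](C(C)C)(C(C)C)C(C)C)c(O[Si](C(C)C)(C(C)C)C(C)C)c1 | intermediate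
7 | methyl 2-diazo-2-[2-{[3,4-bis(TIPS-oxy)phenyl]methoxy}-4-(TIPS-oxy)phenyl]acetate | COC(=O)C(=[N+]=[N-])c1ccc(O[Si](C(C)C)(C(C)C)C(C)C)cc1OCc1ccc(O[Si](C(C)C)(C(C)C)C(C)C)c(O[Si](C(C)C)(C(C)C)C(C)C)c1 | intermediate
8 | methyl (2S,3R)-2-[3,4-bis(TIPS-oxy)phenyl]-6-(TIPS-oxy)-2,3-dihydro-1-benzofuran-3-carboxylate (cis; not isolated) | c1cc2c(cc1O[Si](C(C)C)(C(C)C)C(C)C)O[C@H](c1ccc(O[Si](C(C)C)(C(C)C)C(C)C)c(O[Si](C(C)C)(C(C)C)C(C)C)c1)[C@@H]2C(=O)OC | intermediate
9 | methyl (2S,3S)-2-[3,4-bis(TIPS-oxy)phenyl]-6-(TIPS-oxy)-2,3-dihydro-1-benzofuran-3-carboxylate (trans) | c1cc2c(cc1O[Si](C(C)C)(C(C)C)C(C)C)O[C@H](c1ccc(O[Si](C(C)C)(C(C)C)C(C)C)c(O[Si](C(C)C)(C(C)C)C(C)C)c1)[C@H]2C(=O)OC | intermediate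
10 | (2S,3S)-2-[3,4-bis(TIPS-oxy)phenyl]-6-(TIPS-oxy)-2,3-dihydro-1-benzofuran-3-carbaldehyde (trans) | c1cc2c(cc1O[Si](C(C)C)(C(C)C)C(C)C)O[C@H](c1ccc(O[Si](C(C)C)(C(C)C)C(C)C)c(O[Si](C(C)C)(C(C)C)C(C)C)c1)[C@H]2C=O | intermediate
11 | [(2S,3S)-2-[3,4-bis(TIPS-oxy)phenyl]-6-(TIPS-oxy)-2,3-dihydro-1-benzofuran-3-yl]methylene diacetate | c1cc2c(cc1O[Si](C(C)C)(C(C)C)C(C)C)O[C@H](c1ccc(O[Si](C(C)C)(C(C)C)C(C)C)c(O[Si](C(C)C)(C(C)C)C(C)C)c1)[C@H]2C(OC(C)=O)OC(C)=O | intermediate
12 | 2-methyl-1,3-dioxolan-2-ylium triflate, cis-fused at C3–C4 of the 2,3-trans flavan (not isolated) | c1cc2c(cc1O[Si](C(C)C)(C(C)C)C(C)C)O[C@H](c1ccc(O[Si](C(C)C)(C(C)C)C(C)C)c(O[Si](C(C)C)(C(C)C)C(C)C)c1)[C@H]3OC(C)=[O+][C@@H]23.[O-]S(=O)(=O)C(F)(F)F | intermediate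
13 | (2R,3R,4S)-2-[3,4-bis(TIPS-oxy)phenyl]-3-hydroxy-7-(TIPS-oxy)-3,4-dihydro-2H-chromen-4-yl acetate (2,3-trans-3,4-cis; not isolated) | c1cc2c(cc1O[Si](C(C)C)(C(C)C)C(C)C)O[C@H](c1ccc(O[Si](C(C)C)(C(C)C)C(C)C)c(O[Si](C(C)C)(C(C)C)C(C)C)c1)[C@@H](O)[C@H]2OC(C)=O | intermediate
14 | (2R,3S,4S)-2-[3,4-bis(TIPS-oxy)phenyl]-7-(TIPS-oxy)-3,4-dihydro-2H-chromene-3,4-diol (2,3-trans-3,4-cis) | c1cc2c(cc1O[Si](C(C)C)(C(C)C)C(C)C)O[C@H](c1ccc(O[Si](C(C)C)(C(C)C)C(C)C)c(O[Si](C(C)C)(C(C)C)C(C)C)c1)[C@@H](O)[C@H]2O | intermediate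
15 | (2R,3R,4S)-3,4-cyclic carbonate of 14 | c1cc2c(cc1O[Si](C(C)C)(C(C)C)C(C)C)O[C@H](c1ccc(O[Si](C(C)C)(C(C)C)C(C)C)c(O[Si](C(C)C)(C(C)C)C(C)C)c1)[C@H]3OC(=O)O[C@@H]23 | intermediate
16 | 6-bromo derivative of 15 | Brc1cc2c(cc1O[Si](C(C)C)(C(C)C)C(C)C)O[C@H](c1ccc(O[Si](C(C)C)(C(C)C)C(C)C)c(O[Si](C(C)C)(C(C)C)C(C)C)c1)[C@H]3OC(=O)O[C@@H]23 | intermediate
17 | 6-(4,4,5,5-tetramethyl-1,3,2-dioxaborolan-2-yl) derivative of 15 (not isolated) | CC1(C)OB(OC1(C)C)c1cc2c(cc1O[Si](C(C)C)(C(C)C)C(C)C)O[C@H](c1ccc(O[Si](C(C)C)(C(C)C)C(C)C)c(O[Si](C(C)C)(C(C)C)C(C)C)c1)[C@H]3OC(=O)O[C@@H]23 | intermediate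
18 | 6-boronic acid of 15 | OB(O)c1cc2c(cc1O[Si](C(C)C)(C(C)C)C(C)C)O[C@H](c1ccc(O[Si](C(C)C)(C(C)C)C(C)C)c(O[Si](C(C)C)(C(C)C)C(C)C)c1)[C@H]3OC(=O)O[C@@H]23 | intermediate
19 | cyclic boronate of the 3,4-cis-diol of 14 with boronic acid 18 (not isolated) | c1cc2c(cc1O[Si](C(C)C)(C(C)C)C(C)C)O[C@H](c1ccc(O[Si](C(C)C)(C(C)C)C(C)C)c(O[Si](C(C)C)(C(C)C)C(C)C)c1)[C@H]3OB(O[C@@H]23)c1cc2c(cc1O[Si](C(C)C)(C(C)C)C(C)C)O[C@H](c1ccc(O[Si](C(C)C)(C(C)C)C(C)C)c(O[Si](C(C)C)(C(C)C)C(C)C)c1)[C@H]3OC(=O)O[C@@H]23 | intermediate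
20 | hexakis-O-TIPS fisetinidol-(4β→6)-leucofisetinidin 3,4-cyclic carbonate (upper unit 2,3-trans-3,4-cis, free 3-OH) | CC(C)[Si](C(C)C)(C(C)C)Oc1ccc2c(c1)O[C@H](c1ccc(O[Si](C(C)C)(C(C)C)C(C)C)c(O[Si](C(C)C)(C(C)C)C(C)C)c1)[C@@H](O)[C@H]2c1cc2c(cc1O[Si](C(C)C)(C(C)C)C(C)C)O[C@H](c1ccc(O[Si](C(C)C)(C(C)C)C(C)C)c(O[Si](C(C)C)(C(C)C)C(C)C)c1)[C@H]3OC(=O)O[C@@H]23 | intermediate
21 | hexakis-O-TIPS fisetinidol-(4β→6)-2,3-trans-3,4-cis-leucofisetinidin (three free alcohol OH) | CC(C)[Si](C(C)C)(C(C)C)Oc1ccc2c(c1)O[C@H](c1ccc(O[Si](C(C)C)(C(C)C)C(C)C)c(O[Si](C(C)C)(C(C)C)C(C)C)c1)[C@@H](O)[C@H]2c1cc2c(cc1O[Si](C(C)C)(C(C)C)C(C)C)O[C@H](c1ccc(O[Si](C(C)C)(C(C)C)C(C)C)c(O[Si](C(C)C)(C(C)C)C(C)C)c1)[C@@H](O)[C@H]2O | intermediate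
22 | CNP0280090.1, fisetinidol-(4β→6)-2,3-trans-3,4-cis-leucofisetinidin | Oc1ccc2c(c1)O[C@H](c1ccc(O)c(O)c1)[C@@H](O)[C@H]2c1cc2c(cc1O)O[C@H](c1ccc(O)c(O)c1)[C@@H](O)[C@H]2O | target

**Total step count:** 15. **Longest linear sequence:** 14 steps (steps 1, 2, 4–15).

**Steps most likely to fail**

Step 9 (Proposed new method). What may go wrong: loss of H3 from the acyloxycarbenium ion (enol acetate formation and aromatisation to the benzofuran) may outpace aryl migration, or the C4 cation may be captured intermolecularly by another ring A. The fallback sets out from 10 and comes back at 14. Aldehyde 10 is reduced (NaBH4, EtOH, 0 °C) to [(2S,3R)-2-[3,4-bis(TIPS-oxy)phenyl]-6-(TIPS-oxy)-2,3-dihydro-1-benzofuran-3-yl]methanol F1, which is converted (MsCl, Et3N, CH2Cl2, 0 °C) into its methanesulfonate F2. Buffered acetolysis (KOAc, AcOH, 80 °C), the classical aryl-assisted solvolysis, should let the same ring-A carbon bridge and migrate, with acetate opening the phenonium ion at C3 with inversion, to give the ring-expanded (2R,3S)-2,3-trans-flavan-3-yl acetate F3. Benzylic oxidation at C4 with DDQ in wet CH2Cl2 (the known C4 functionalisation of flavan-3-ol derivatives) then generates the C4 cation, which the neighbouring 3-acetoxy group and water should convert into hydroxy acetate 13. Methanolysis (K2CO3, MeOH, 0 °C) gives 14.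

Step 13 (Proposed new method). What may go wrong: protodeboronation of the electron-rich aryl boron unit before aryl transfer, or intermolecular capture of the C4 cation with loss of facial control. The fallback sets out from 14 and 15 and comes back at 20. It is the known intermolecular Friedel–Crafts coupling of a flavan-4-yl cation with a nucleophilic flavan: 14 is ionised at C4 (TMSOTf cat., CH2Cl2, −40 °C) in the presence of excess 15 (4 equiv), which should react at C6. This should give 20 together with its C4 epimer, the 3,4-trans (4α) dimer F4, from which 20 is separated by chromatography. Steps 11 and 12 are then not needed.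

Step 12. What may go wrong: slow oxidative addition at the hindered, electron-rich bromide, and protodeboronation at 80 °C or during pinacol cleavage. The fallback sets out from 16 and comes back at 18. It replaces palladium catalysis by bromine–lithium exchange with in situ trapping: n-BuLi is added to 16 and B(Oi-Pr)3 in THF/toluene at −95 °C, so that the aryllithium is captured as the lithium aryl(triisopropoxy)borate F5 before it can attack the carbonate. Aqueous NH4Cl work-up gives 18.

**Further compounds**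
F1 | step 9 | [(2S,3R)-2-[3,4-bis(TIPS-oxy)phenyl]-6-(TIPS-oxy)-2,3-dihydro-1-benzofuran-3-yl]methanol | c1cc2c(cc1O[Si](C(C)C)(C(C)C)C(C)C)O[C@H](c1ccc(O[Si](C(C)C)(C(C)C)C(C)C)c(O[Si](C(C)C)(C(C)C)C(C)C)c1)[C@H]2CO
F2 | step 9 | [(2S,3R)-2-[3,4-bis(TIPS-oxy)phenyl]-6-(TIPS-oxy)-2,3-dihydro-1-benzofuran-3-yl]methyl methanesulfonate | c1cc2c(cc1O[Si](C(C)C)(C(C)C)C(C)C)O[C@H](c1ccc(O[Si](C(C)C)(C(C)C)C(C)C)c(O[Si](C(C)C)(C(C)C)C(C)C)c1)[C@H]2COS(C)(=O)=O
F3 | step 9 | (2R,3S)-2-[3,4-bis(TIPS-oxy)phenyl]-7-(TIPS-oxy)-3,4-dihydro-2H-chromen-3-yl acetate | c1cc2c(cc1O[Si](C(C)C)(C(C)C)C(C)C)O[C@H](c1ccc(O[Si](C(C)C)(C(C)C)C(C)C)c(O[Si](C(C)C)(C(C)C)C(C)C)c1)[C@@H](OC(C)=O)C2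
F4 | step 13 | C4 epimer of 20 (upper unit 2,3-trans-3,4-trans) | CC(C)[Si](C(C)C)(C(C)C)Oc1ccc2c(c1)O[C@H](c1ccc(O[Si](C(C)C)(C(C)C)C(C)C)c(O[Si](C(C)C)(C(C)C)C(C)C)c1)[C@@H](O)[C@@H]2c1cc2c(cc1O[Si](C(C)C)(C(C)C)C(C)C)O[C@H](c1ccc(O[Si](C(C)C)(C(C)C)C(C)C)c(O[Si](C(C)C)(C(C)C)C(C)C)c1)[C@H]3OC(=O)O[C@@H]23
F5 | step 12 | lithium triisopropoxy(aryl)borate of the lower-unit carbonate | [Li+].CC(C)O[B-](OC(C)C)(OC(C)C)c1cc2c(cc1O[Si](C(C)C)(C(C)C)C(C)C)O[C@H](c1ccc(O[Si](C(C)C)(C(C)C)C(C)C)c(O[Si](C(C)C)(C(C)C)C(C)C)c1)[C@H]3OC(=O)O[C@@H]23
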